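## Structural features

Oncostemonol B (17) consists of two 5-alkylresorcinol rings, ring A and ring B, joined through their C5 carbons by an unbranched sixteen-carbon chain. Seven methylenes lie on each side of a central C8'=C9' double bond of Z configuration. The molecule has no stereogenic sp3 carbon, so no stereocentres stand next to each other; the Z olefin is the only stereochemical element and must be carried through unchanged. Without its acetyl group the compound would be symmetric, with four equivalent phenolic hydroxyls; the single acetate on one oxygen of ring A is all that distinguishes the two ends. The fragile groups are the aryl acetate (cleaved or shifted by base, nucleophiles, or protic acid in alcohols), the Z alkene (hydrogenation, radical or acid isomerisation, electrophiles) and the electron-rich free phenols (oxidation). The carbon skeleton is simple; the real difficulty is placing exactly one acyl group on one of four chemically equivalent oxygens without a statistical mixture. The key step uses the fact that the C1-acetoxy/C3-hydroxy/C5-alkyl pattern of ring A is the enol acetate of a 5-alkylcyclohexane-1,3-dione, one dehydrogenation below the arene. Such a dione can carry only one enol acetate, so the acetate count is fixed before ring A becomes aromatic, while ring B stays masked as its bis(methoxymethyl) ether.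

## Logic of the disconnections

17 ⇒ 16. The two O–CH2 bonds of the acetals on ring B are cut. Ring B's hydroxyls must stay invisible while ring A receives its acetate, so their release is the last operation. The gain is that the one-acetate problem is confined to ring A. The forward step must be aprotic, non-basic and non-reducing, so that the aryl acetate and the Z olefin survive.

16 ⇒ 14 (through 15). The acetyl C–O bond is cut and two hydrogens are returned to ring A. This leads back to a symmetric dione whose two oxygens need not be told apart, and whose carbocycle is easy to make. The forward step must stop at the single enol acetate 15. The oxidant must meet neither free anhydride nor base, otherwise the new phenol is acetylated or the acyl group moves; excess anhydride, pyridine and acetic acid are therefore stripped before DDQ is added. The oxidant must also spare ring B, the olefin and the acetals.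

14 ⇒ 9 + 10 (through 11, 12, 13). In ring A the C4–C5 bond (Michael addition) and the C2–C3 bond (Claisen condensation) are cut, and a carboxyl group is put back on C4. This is the classical assembly of 5-substituted cyclohexane-1,3-diones: four ring carbons come from 9 and two from 10. Ring A is thereby reduced to an acyclic enone. The hydrolysis and decarboxylation must be run without strong mineral acid because of the acetals.

9 ⇒ 7 + 8, and 7 ⇒ 6. The C3=C4 bond of the enone is cut (Wittig), and the aldehyde is traced to the methyl ester. The ester carbon of 6 thus becomes C5 of ring A. The forward reduction must stop at the aldehyde; the geometry of the new enone is irrelevant because it is consumed.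

6 ⇒ 5 + 2. The aryl–C(sp3) bond at ring B is cut. One carboxyl of the C18 chain sits exactly where ring B must be attached, so its extrusion as CO2 leaves the seven-methylene arm. The whole chain, with the Z olefin already in place, then comes from one building block, and ring B from an aryl bromide. The coupling must leave the olefin, the methyl ester and the acetals alone, and the rates of activation of the two electrophiles must match.

5 ⇒ 4 ⇒ 3, and 2 ⇒ 1. The acyl–O bonds of the activated ester and of the methyl ester are cut, and the acetal O–CH2 bonds on the bromide. Telling the two carboxyls of 3 apart is the only statistical operation of the route; it is placed at the cheapest point, where unwanted material can be recycled.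

## Other disconnections considered

Alternative 1: Both arenes are cut at once, each between the ester-bearing ring carbon and the chain-bearing ring carbon. The key-step product would be dimethyl 6,6'-[(Z)-hexadec-8-ene-1,16-diyl]bis(2,4-dihydroxybenzoate) A1, arising from the open-chain dimethyl (Z)-3,5,7,24,26,28-hexaoxotriacont-15-enedioate A2. In mild aqueous base each triketo ester terminus of A2 should cyclise by aldol addition of C2 to the C7 carbonyl, then dehydrate and enolise to the arene.
- In its favour: both rings form in one two-directional operation, the oxidation level of the arene is already present so no oxidant is needed, and the carboxyl carbons of 3 become ring carbons.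
- Against it: A2 must be built from an activated derivative of 3 by twofold acylation of a polyanion of a polyketo ester, with stoichiometric strong base at low temperature. Its termini can also close the wrong way (Claisen-type closure or lactonisation to a pyranone). A1 carries two surplus ester groups that must be hydrolysed and decarboxylated to 5,5'-[(Z)-hexadec-8-ene-1,16-diyl]bis(benzene-1,3-diol) A3. The single acetate must then be placed on one of four equivalent hydroxyls, which can only be done statistically.
- Comparison: on structure it treats the molecule as symmetric and defers the differentiation to the last step, whereas the chosen plan makes the ends different from step 2 on. On mechanism both build ring A by carbonyl condensation, and the alternative is the better in needing no dehydrogenation. On step count it is the equal or the better (about five operations from 3), but this is paid for with polyanion chemistry and a statistical final step.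

Alternative 2: The benzylic C1'–C2' bond is cut at both ends. The key-step product would be (Z)-1,16-bis(3,5-dimethoxyphenyl)hexadec-8-ene A4, made from two molecules of 3,5-dimethoxytoluene A5 and (Z)-1,14-dibromotetradec-7-ene A6. A5 would be metalated at the methyl group with n-BuLi, KOt-Bu and 2,2,6,6-tetramethylpiperidine, and the benzyl anions would displace both bromides.
- In its favour: the arenes are bought ready-made, no transition metal and no oxidation are needed, both C–C bonds form in one operation, and the olefin is remote from the basic centre.
- Against it: A6 has two carbons fewer per arm than 3 and needs its own synthesis, for example twofold alkyne alkylation and Z-selective semi-reduction. Ring metalation between the methoxy groups competes with lateral metalation. The basic benzyl anion can eliminate HBr from a primary bromide. Four aryl methyl ethers must be cleaved with BBr3 or hot thiolate in the presence of the Z olefin, giving A3 and hence the same statistical mono-acetylation.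
- Comparison: on structure it is equal in taking the Z olefin from a building block, but it does not use the cheap C18 diacid. On mechanism it is the better in avoiding both the nickel step and the unprecedented oxidation. Its key step is the shortest carbon assembly of all, but with the synthesis of A6, the demethylation and the statistical acetylation the total is no shorter, and the end game is less controlled.

Alternative 3: Both aryl–C1' bonds are cut. The key-step product would be (Z)-1,16-bis[3,5-bis(tert-butyldimethylsilyloxy)phenyl]hexadec-8-ene A7, made from bis(1,3-dioxoisoindolin-2-yl) (Z)-octadec-9-enedioate A8 and two molecules of 1-bromo-3,5-bis(tert-butyldimethylsilyloxy)benzene A9. The coupling would run under cathodic reduction with NiCl2 and 2,2'-bipyridine, with loss of two CO2.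
- In its favour: the complete skeleton is reached in two operations from 3, the bond type is the one used in step 4 of the chosen plan, no half-esterification is needed, and fluoride desilylation is harmless to the olefin.
- Against it: both ends must couple in the same flask, electrolysis equipment is needed, and desilylation leads to A3. Because the four hydroxyls of A3 are equivalent, any mono-acetate is the target, so there is no regiochemical problem; the degree of acetylation, however, is governed by statistics. The ceiling for the mono-ester lies well below one half per pass, and non-, mono- and poly-acetylated polyphenols must be separated and recycled.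
- Comparison: on step economy this alternative is clearly the better (about four operations against nine). On mechanism it is the equal in precedent for the C–C bond and the better in risk, since it avoids step 8 altogether. The chosen plan is the better on one point only: the number of acetates is set by construction and not by statistics.

Key step: step 8

Remark on the chemistry: the sp3 stereocentres that appear in 11, 12, 13 and 15 form without control and are all erased by decarboxylation and aromatisation. The C18 diacid loses one carboxyl carbon at ring B and its other carboxyl carbon becomes C5 of ring A, which leaves the required sixteen-carbon linker with the Z olefin at C8'.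

## Route

Step 1
Reactants: 1 5-bromoresorcinol (5-bromobenzene-1,3-diol)
Product: 2 1-bromo-3,5-bis(methoxymethoxy)benzene
Conditions: MOMCl (2.5 equiv, commercial solution in MeOAc), i-Pr2NEt (3 equiv), CH2Cl2, 0 °C to rt
Reagents that add atoms: chloromethyl methyl ether, COCCl
Why: O-alkylation of both phenols by the chloromethyl ether (Williamson-type acetal formation) with a hindered amine as acid scavenger; the aryl bromide is inert, and the diluted commercial reagent avoids handling neat MOMCl.

Step 2
Reactants: 3 (Z)-octadec-9-enedioic acid
Product: 4 (Z)-18-methoxy-18-oxooctadec-9-enoic acid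
Conditions: MeOH (1.2 equiv), H2SO4 (cat.), PhMe, 60 °C; chromatography, recycle of unreacted and twice-esterified material
Reagents that add atoms: methanol, CO
Why: Fischer esterification with methanol as the limiting reagent distributes one methyl group statistically, so the half ester should be the largest single fraction and is separated by its polarity; the isolated Z olefin is inert to catalytic acid at this temperature.

Step 3
Reactants: 4 (Z)-18-methoxy-18-oxooctadec-9-enoic acid
Product: 5 1-(1,3-dioxoisoindolin-2-yl) 18-methyl (Z)-octadec-9-enedioate
Conditions: N-hydroxyphthalimide (1.1 equiv), DIC (1.1 equiv), DMAP (5 mol %), CH2Cl2, rt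
Reagents that add atoms: N-hydroxyphthalimide, ON1C(=O)c2ccccc2C1=O
Why: Steglich-type carbodiimide esterification converts the free acid into the redox-active N-acyloxyphthalimide; the methyl ester and the olefin are spectators.

Step 4
Reactants: 5 1-(1,3-dioxoisoindolin-2-yl) 18-methyl (Z)-octadec-9-enedioate; 2 1-bromo-3,5-bis(methoxymethoxy)benzene (1.5 equiv)
Product: 6 methyl (Z)-17-[3,5-bis(methoxymethoxy)phenyl]heptadec-9-enoate
Conditions: NiBr2(MeOCH2CH2OMe) (10 mol %), 4,4'-di-tert-butyl-2,2'-bipyridine (10 mol %), Zn (2 equiv), DMA, 25 °C
Reagents that add atoms: none
Why: Nickel-catalysed reductive decarboxylative cross-electrophile coupling: zerovalent nickel inserts into the aryl bromide, single-electron reduction of the N-acyloxyphthalimide releases CO2 and a primary alkyl radical, and the arylnickel species captures it and forms the aryl–C(sp3) bond by reductive elimination. The radical lies seven carbons from the olefin, so only eight-membered or larger ring closures are possible and should not compete; the Z geometry is not touched.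

Step 5
Reactants: 6 methyl (Z)-17-[3,5-bis(methoxymethoxy)phenyl]heptadec-9-enoate
Product: 7 (Z)-17-[3,5-bis(methoxymethoxy)phenyl]heptadec-9-enal
Conditions: i-Bu2AlH (1.05 equiv), CH2Cl2, −78 °C; MeOH, then aq. KNaC4H4O6 (potassium sodium tartrate)
Reagents that add atoms: none
Why: Partial reduction of a methyl ester with diisobutylaluminium hydride; the tetrahedral aluminium hemiacetal is stable at −78 °C and releases the aldehyde only on work-up, and acetals and the internal olefin do not react at this temperature.

Step 6
Reactants: 7 (Z)-17-[3,5-bis(methoxymethoxy)phenyl]heptadec-9-enal; 8 1-(triphenylphosphoranylidene)propan-2-one (1.3 equiv)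
Product: 9 (3E,12Z)-20-[3,5-bis(methoxymethoxy)phenyl]icosa-3,12-dien-2-one
Conditions: PhMe, 80 °C
Reagents that add atoms: none
Why: Wittig olefination with a stabilised ylide should give the E methyl enone; the geometry of this new olefin is immaterial because it is consumed in step 7, and the remote Z olefin is unaffected.

Step 7
Reactants: 9 (3E,12Z)-20-[3,5-bis(methoxymethoxy)phenyl]icosa-3,12-dien-2-one; 10 diethyl malonate (1.2 equiv)
Product: 14 5-{(Z)-16-[3,5-bis(methoxymethoxy)phenyl]hexadec-8-en-1-yl}cyclohexane-1,3-dione, via Michael adduct 11 (not isolated), via annulated dioxo ester 12 (not isolated), via dioxo acid 13 (not isolated)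
Conditions: NaOEt (1.2 equiv), EtOH, reflux; then aq. NaOH (3 equiv), reflux; then AcOH to pH 4–5, 60 °C
Reagents that add atoms: none
Why: Michael addition of the malonate to the enone, then intramolecular Claisen condensation of the methyl ketone enolate onto one ester (six-membered ring), saponification, and decarboxylation of the vinylogous β-keto acid: the sequence by which dimedone and 5-alkylcyclohexane-1,3-diones are made. Acidification with acetic acid only keeps the aryl methoxymethyl acetals intact, and C5 of the product carries two identical ring arms, so no stereocentre remains.

Step 8
Reactants: 14 5-{(Z)-16-[3,5-bis(methoxymethoxy)phenyl]hexadec-8-en-1-yl}cyclohexane-1,3-dione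
Product: 16 3-{(Z)-16-[3,5-bis(methoxymethoxy)phenyl]hexadec-8-en-1-yl}-5-hydroxyphenyl acetate, via enol acetate 15 (not isolated)
Conditions: Ac2O (1.2 equiv), pyridine (1.5 equiv), CH2Cl2, 0 °C to rt; evaporate and co-evaporate with PhMe; then DDQ (1.15 equiv), dry PhMe, 80 °C
Reagents that add atoms: acetic anhydride, CC(=O)OC(C)=O
Why: Proposed new method: acetic anhydride and pyridine convert the fully enolised dione, whose two oxygens are equivalent, into its only possible mono enol acetate 15, which is the known O-acylation of cyclic 1,3-diones. After anhydride, pyridine and acetic acid have been stripped, DDQ should abstract hydride from C5 of a dienol tautomer of 15; enolisation through C4 or through C6 leads to the same hydroxy-acetoxy-cyclohexadienyl cation, which is the protonated arene, and loss of a proton gives the phenol with the acetyl group still on the oxygen that carried it. The closest known reactions are the DDQ and Pd(OCOCF3)2–oxygen dehydrogenations of cyclohexenones to phenols and the iodine–methanol conversion of cyclohexane-1,3-diones into 3-methoxyphenols; new here is that an acyl group, not an alkyl group, rides on the enol oxygen through the oxidation in one flask. No ring is closed, since ring A already exists and is only aromatised, and no stereocentre is created; the racemic centre at C5 of 15 disappears. The step needs exactly one acetate, which is secured because the vinylogous ester carbonyl of 15 is not acylated further under these conditions and no anhydride is left when the phenol appears. It needs the acetyl group to stay off C2 and not move between molecules, which is secured by the absence of acyl-transfer catalysts and of base during the oxidation. It needs DDQ to act on ring A only: the benzylic carbon of ring B is meta to both alkoxy groups and gains no oxygen stabilisation on hydride loss, the isolated Z olefin is a poor hydride donor, and methoxymethyl acetals tolerate DDQ. The hydroquinone formed is poorly soluble in toluene and should separate, which limits contact of the product with the only acid generated.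

Step 9
Reactants: 16 3-{(Z)-16-[3,5-bis(methoxymethoxy)phenyl]hexadec-8-en-1-yl}-5-hydroxyphenyl acetate
Product: 17 3-[(Z)-16-(3,5-dihydroxyphenyl)hexadec-8-en-1-yl]-5-hydroxyphenyl acetate (oncostemonol B)
Conditions: ZnBr2 (2 equiv), n-PrSH (4 equiv), CH2Cl2, 0 °C to rt, argon, dark, short reaction time
Reagents that add atoms: none
Why: Lewis-acid-assisted thiolysis of aryl methoxymethyl ethers: ZnBr2 activates the acetal and the thiol takes up the methoxymethyl fragment. The medium contains no base, no alcohol and no reductant, so the aryl acetate should not be transesterified and the olefin is not touched.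

## Compound list

1 | 5-bromoresorcinol (5-bromobenzene-1,3-diol) | Oc1cc(O)cc(Br)c1 | starting material
2 | 1-bromo-3,5-bis(methoxymethoxy)benzene | COCOc1cc(Br)cc(OCOC)c1 | intermediate
3 | (Z)-octadec-9-enedioic acid | OC(=O)CCCCCCC/C=C\CCCCCCCC(=O)O | starting material
4 | (Z)-18-methoxy-18-oxooctadec-9-enoic acid | COC(=O)CCCCCCC/C=C\CCCCCCCC(=O)O | intermediate
5 | 1-(1,3-dioxoisoindolin-2-yl) 18-methyl (Z)-octadec-9-enedioate | COC(=O)CCCCCCC/C=C\CCCCCCCC(=O)ON1C(=O)c2ccccc2C1=O | intermediate
6 | methyl (Z)-17-[3,5-bis(methoxymethoxy)phenyl]heptadec-9-enoate | COC(=O)CCCCCCC/C=C\CCCCCCCc1cc(OCOC)cc(OCOC)c1 | intermediate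
7 | (Z)-17-[3,5-bis(methoxymethoxy)phenyl]heptadec-9-enal | O=CCCCCCCC/C=C\CCCCCCCc1cc(OCOC)cc(OCOC)c1 | intermediate
8 | 1-(triphenylphosphoranylidene)propan-2-one | CC(=O)C=P(c1ccccc1)(c1ccccc1)c1ccccc1 | starting material
9 | (3E,12Z)-20-[3,5-bis(methoxymethoxy)phenyl]icosa-3,12-dien-2-one | CC(=O)/C=C/CCCCCCC/C=C\CCCCCCCc1cc(OCOC)cc(OCOC)c1 | intermediate
10 | diethyl malonate | CCOC(=O)CC(=O)OCC | starting material
11 | diethyl 2-{(Z)-20-[3,5-bis(methoxymethoxy)phenyl]-2-oxoicos-12-en-4-yl}propanedioate (racemic, not isolated) | CCOC(=O)C(C(=O)OCC)C(CC(C)=O)CCCCCCC/C=C\CCCCCCCc1cc(OCOC)cc(OCOC)c1 | intermediate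
12 | ethyl 6-{(Z)-16-[3,5-bis(methoxymethoxy)phenyl]hexadec-8-en-1-yl}-2,4-dioxocyclohexane-1-carboxylate (racemic, mixture of diastereomers and enol forms, present as its sodium enolate, not isolated) | CCOC(=O)C1C(=O)CC(=O)CC1CCCCCCC/C=C\CCCCCCCc2cc(OCOC)cc(OCOC)c2 | intermediate
13 | 6-{(Z)-16-[3,5-bis(methoxymethoxy)phenyl]hexadec-8-en-1-yl}-2,4-dioxocyclohexane-1-carboxylic acid (racemic, not isolated) | OC(=O)C1C(=O)CC(=O)CC1CCCCCCC/C=C\CCCCCCCc2cc(OCOC)cc(OCOC)c2 | intermediate
14 | 5-{(Z)-16-[3,5-bis(methoxymethoxy)phenyl]hexadec-8-en-1-yl}cyclohexane-1,3-dione | O=C1CC(CCCCCCC/C=C\CCCCCCCc2cc(OCOC)cc(OCOC)c2)CC(=O)C1 | intermediate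
15 | 5-{(Z)-16-[3,5-bis(methoxymethoxy)phenyl]hexadec-8-en-1-yl}-3-oxocyclohex-1-en-1-yl acetate (racemic, not isolated) | CC(=O)OC1=CC(=O)CC(CCCCCCC/C=C\CCCCCCCc2cc(OCOC)cc(OCOC)c2)C1 | intermediate
16 | 3-{(Z)-16-[3,5-bis(methoxymethoxy)phenyl]hexadec-8-en-1-yl}-5-hydroxyphenyl acetate | CC(=O)Oc1cc(O)cc(CCCCCCC/C=C\CCCCCCCc2cc(OCOC)cc(OCOC)c2)c1 | intermediate
17 | 3-[(Z)-16-(3,5-dihydroxyphenyl)hexadec-8-en-1-yl]-5-hydroxyphenyl acetate (oncostemonol B) | CC(=O)Oc1cc(O)cc(CCCCCCC/C=C\CCCCCCCc2cc(O)cc(O)c2)c1 | target

## Step count and least certain steps

Total: 9 steps (steps 1–9). Longest linear sequence: 8 steps (3 to 17, steps 2–9); the branch from 1 joins at step 4.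

**Step 8 (key step, the only step without direct precedent).**
- What may go wrong: the dehydrogenation may stall because the vinylogous anhydride 15 enolises slowly without acid or base. The acetyl group may be transferred between molecules, or onto the newly formed phenol if any anhydride or pyridine survives the evaporation. Adventitious water may hydrolyse 15 back to 14. Excess DDQ may oxidise the product phenol further.
- Fallback, by known chemistry only, setting out from 6 and returning to the route at 16; it brings ring A in already aromatic and already acetylated. Saponification of 6 (LiOH, THF/H2O, then citric acid) would give (Z)-17-[3,5-bis(methoxymethoxy)phenyl]heptadec-9-enoic acid F1. Activation as in step 3 would give 1,3-dioxoisoindolin-2-yl (Z)-17-[3,5-bis(methoxymethoxy)phenyl]heptadec-9-enoate F2. Nickel-catalysed reductive coupling under the conditions of step 4 with 5-bromo-1,3-phenylene diacetate F3 (from 1, Ac2O, pyridine) should give 5-{(Z)-16-[3,5-bis(methoxymethoxy)phenyl]hexadec-8-en-1-yl}-1,3-phenylene diacetate F4. Partial methanolysis of F4 (K2CO3, 1 equiv, MeOH, −20 °C) is then stopped at the mono-ester 16; the phenoxide formed first deactivates the remaining ester, and doubly cleaved material is re-acetylated to F4. The fallback replaces steps 5–8 by four operations plus the preparation of F3 and reintroduces a mono-functionalisation of two equivalent esters, but each reaction in it is of a known type.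

**Step 4.**
- What may go wrong: the rates of activation of the two electrophiles may not match. If the N-acyloxyphthalimide is reduced faster than the electron-rich aryl bromide undergoes oxidative addition, the alkyl radical is lost to hydrogen abstraction or dimerisation.
- Fallback, setting out from 2 and 5 and returning at 6; it exchanges the cross-electrophile manifold for a nucleophile–electrophile coupling. Bromine–lithium exchange on 2 (n-BuLi, THF, −78 °C) gives [3,5-bis(methoxymethoxy)phenyl]lithium F5. Transmetalation with ZnCl2 gives chloro[3,5-bis(methoxymethoxy)phenyl]zinc F6. F6 is coupled with 5 in a decarboxylative Negishi-type reaction (NiCl2(MeOCH2CH2OMe), 4,4'-di-tert-butyl-2,2'-bipyridine, THF/DMF, rt) to give 6; only the redox-active ester then has to be reduced.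

**Step 7.**
- What may go wrong: the aryl methoxymethyl acetals may be lost while the hot solution is acidified for decarboxylation, and the decarboxylation may be incomplete if the pH is kept high to protect them.
- Fallback, setting out from 12 and returning at 14. 12 is isolated after the annulation by acidifying the cold ethanolic enolate solution with AcOH. Its ester group is then removed under neutral Krapcho conditions (NaCl, H2O, DMSO, 130 °C), so no acidic aqueous phase is involved. No compound outside the list is made (F0).

**Step 9.**
- What may go wrong: thiyl radicals formed from the thiol by traces of oxygen or light may add reversibly to the olefin and isomerise it from Z to E. The Lewis acid and thiol may also slowly cleave or transfer the aryl acetate.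
- Fallback, setting out from 16 and returning at 17; it uses neither thiol nor protic acid. TMSOTf (4 equiv) and 2,2'-bipyridyl (6 equiv) in MeCN at 0 °C should exchange both aryl methoxymethyl ethers for silyl ethers and silylate the free phenol, giving 3-{(Z)-16-[3,5-bis(trimethylsilyloxy)phenyl]hexadec-8-en-1-yl}-5-(trimethylsilyloxy)phenyl acetate F7. Stirring with water at rt hydrolyses the three aryl silyl ethers to 17.

## Further compounds

F1 | step 8 | (Z)-17-[3,5-bis(methoxymethoxy)phenyl]heptadec-9-enoic acid | OC(=O)CCCCCCC/C=C\CCCCCCCc1cc(OCOC)cc(OCOC)c1
F2 | step 8 | 1,3-dioxoisoindolin-2-yl (Z)-17-[3,5-bis(methoxymethoxy)phenyl]heptadec-9-enoate | O=C(CCCCCCC/C=C\CCCCCCCc1cc(OCOC)cc(OCOC)c1)ON1C(=O)c2ccccc2C1=O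
F3 | step 8 | 5-bromo-1,3-phenylene diacetate | CC(=O)Oc1cc(Br)cc(OC(C)=O)c1
F4 | step 8 | 5-{(Z)-16-[3,5-bis(methoxymethoxy)phenyl]hexadec-8-en-1-yl}-1,3-phenylene diacetate | CC(=O)Oc1cc(OC(C)=O)cc(CCCCCCC/C=C\CCCCCCCc2cc(OCOC)cc(OCOC)c2)c1
F5 | step 4 | [3,5-bis(methoxymethoxy)phenyl]lithium | [Li]c1cc(OCOC)cc(OCOC)c1
F6 | step 4 | chloro[3,5-bis(methoxymethoxy)phenyl]zinc | Cl[Zn]c1cc(OCOC)cc(OCOC)c1
F0 | step 7 | none | none
F7 | step 9 | 3-{(Z)-16-[3,5-bis(trimethylsilyloxy)phenyl]hexadec-8-en-1-yl}-5-(trimethylsilyloxy)phenyl acetate | CC(=O)Oc1cc(O[Si](C)(C)C)cc(CCCCCCC/C=C\CCCCCCCc2cc(O[Si](C)(C)C)cc(O[Si](C)(C)C)c2)c1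
A1 | alternative 1 | dimethyl 6,6'-[(Z)-hexadec-8-ene-1,16-diyl]bis(2,4-dihydroxybenzoate) | COC(=O)c1c(O)cc(O)cc1CCCCCCC/C=C\CCCCCCCc1cc(O)cc(O)c1C(=O)OC
A2 | alternative 1 | dimethyl (Z)-3,5,7,24,26,28-hexaoxotriacont-15-enedioate | COC(=O)CC(=O)CC(=O)CC(=O)CCCCCCC/C=C\CCCCCCCC(=O)CC(=O)CC(=O)CC(=O)OC
A3 | alternative 1 | 5,5'-[(Z)-hexadec-8-ene-1,16-diyl]bis(benzene-1,3-diol) | Oc1cc(O)cc(CCCCCCC/C=C\CCCCCCCc2cc(O)cc(O)c2)c1
A4 | alternative 2 | (Z)-1,16-bis(3,5-dimethoxyphenyl)hexadec-8-ene | COc1cc(CCCCCCC/C=C\CCCCCCCc2cc(OC)cc(OC)c2)cc(OC)c1
A5 | alternative 2 | 3,5-dimethoxytoluene | COc1cc(C)cc(OC)c1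
A6 | alternative 2 | (Z)-1,14-dibromotetradec-7-ene | BrCCCCCC/C=C\CCCCCCBr
A7 | alternative 3 | (Z)-1,16-bis[3,5-bis(tert-butyldimethylsilyloxy)phenyl]hexadec-8-ene | CC(C)(C)[Si](C)(C)Oc1cc(O[Si](C)(C)C(C)(C)C)cc(CCCCCCC/C=C\CCCCCCCc2cc(O[Si](C)(C)C(C)(C)C)cc(O[Si](C)(C)C(C)(C)C)c2)c1
A8 | alternative 3 | bis(1,3-dioxoisoindolin-2-yl) (Z)-octadec-9-enedioate | O=C(CCCCCCC/C=C\CCCCCCCC(=O)ON1C(=O)c2ccccc2C1=O)ON1C(=O)c2ccccc2C1=O
A9 | alternative 3 | 1-bromo-3,5-bis(tert-butyldimethylsilyloxy)benzene | CC(C)(C)[Si](C)(C)Oc1cc(Br)cc(O[Si](C)(C)C(C)(C)C)c1
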